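## Structural features

The target is a 6/6-fused carbobicycle (halimane numbering throughout): ring A (C1–C5, C10) and ring B (C5–C10) share the C5–C10 bond, and the only ring alkene, C1=C10, sits at the fusion, so C5 is the sole fusion stereocentre. Ring A carries quaternary C4 (CH3 = C19, CO2H = C18) bonded to tertiary C5; ring B carries tertiary C8 (CH3 = C17) bonded to quaternary C9 (CH3 = C20 and the C11–C15 chain). On ring B the C4 branch at C5, the C8 methyl and the C9 methyl lie on one face, opposite H5, H8 and the side chain; the configuration is 4S,5S,8R,9S. The chain ends in an E-trisubstituted C13=C14 alkene whose allylic C15 oxygen is a propanoate. Fragile points are the allylic ester (base, nucleophiles, ionisation), the γ,δ-unsaturated acid (lactonisation onto C10 under protic or halonium activation), the C1=C10 alkene (acid can move it to C5=C10) and the neopentyl-type C18 carboxyl, which is hard to release from a simple ester. The real difficulty is the pair of quaternary carbons, each beside a stereocentre, and the relay of configuration from C8/C9 to C4/C5 across the sp2 carbon C10. The key step exploits that C1=C10 is a trisubstituted alkene between C2 and a C10 flanked by C9 and C5: it is cut into a methylidene on C10 of an intact ring B and a terminal C1 vinyl on a butenyl arm of C4, and ring-closing metathesis can only rejoin them at C1=C10.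

## Logic of the disconnections

22 ⇒ 20 + 21. The acyl–O15 bond is cut. The propanoate is the only enolisable, base-labile group, so it is added last and every strong-base step is freed from it. The forward step must acylate the primary allylic alcohol and leave the hindered C18 acid free.

20 ⇒ 19. The O15–Si bond is cut. A silyl ether survives amide bases, the boron reagent and the ruthenium carbene, and falls to fluoride without acid. The release must not touch the acid or the alkenes.

19 ⇒ 18. The C1=C10 alkene is cut into a C10 methylidene and a C1 vinyl. Ring A disappears and a monocyclic ring B with all four stereocentres remains. The forward step must close a trisubstituted cyclohexene at a hindered 1,1-disubstituted alkene and ignore the C13=C14 alkene.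

18 ⇒ 16. The C4–C19 bond is cut. An α-methyl-α-alkyl ester enolate has no reliable geometry, whereas the enediolate of the acid has none to control. The quaternary centre becomes a tertiary one; the methyl group must enter on one face under the influence of C5.

16 ⇒ 13. The C4–C5 bond is cut with transposition to C5=C10 and an O–C bond at the exocyclic carbon. One [3,3] shift then makes the C4–C5 bond, the C10 methylidene and the free C18 acid. The pieces are a ring B allylic ester and a linear acid. The bond must form on the ring face that carries both methyls, which the ring itself does not favour, so a chiral enolate controller has to decide it.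

13 ⇒ 11 + 12. The ester C–O bond is cut, giving an allylic alcohol and a commercial acid. Only a mild acylation is required.

11 ⇒ 10 ⇒ 9 ⇒ 8 ⇒ 7. The C10–CH2OH bond is cut (cross-coupling at an alkenyl triflate), then the silyl ether and the allylic alcohol are traced back to an enoate, and the triflate to a ketone. Quaternary C9 leaves C5 as the only enolisable position, so the C5=C10 alkene is regiodefined. The triflation must be non-basic because the enoate γ-hydrogens are acidic, and the later reduction must spare the triflate.

7 ⇒ 5 + 6. The C13=C14 alkene is cut by olefination logic. The forward step must react at the methyl ketone only and give the E isomer.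

5 ⇒ 3 + 4, then 3 ⇒ 1. The C9–C11 bond is cut (conjugate addition of an enol ether to an enone), then the C8–C17 bond (catalytic asymmetric conjugate addition of methyl). C8 is set by the catalyst and C9 by attack anti to the C8 methyl, which puts the two methyls cis as required.

## Other disconnections considered

Alternative 1: The cut is C5–C10 and C8–C9. The forward step would be a Lewis-acid-promoted (Et2AlCl) intramolecular Diels–Alder reaction of the triene A1 (E,E-diene C5–C8, E-enone C9=C10, tether C1–C4) to the cis-fused ketone A2.
- In favour: both rings and two bonds form in one suprafacial event. The cis relation of the C4 branch and C17 follows from the diene geometry, and the orientation at C9 from the enone geometry. On relating C5 to C8 and C9 this is the better plan, since the chosen route needs reagent control in step 9 for that.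
- Against: the β,β-disubstituted enone is a sluggish dienophile and must create quaternary C9. Facial selection rests on the acyclic quaternary C4, whose CH3 and CO2CH3 differ little in size. A1 needs an isolated quaternary stereocentre made enantioselectively and three stereodefined alkenes.
- Comparison: the key step does not fix the alkene position. After it, the C1 oxygen must be removed with the alkene placed at C1=C10 (enol triflate toward C10, then reduction), C6=C7 saturated beside C13=C14, and the hindered methyl ester cleaved. That is at least five operations after the key step against two here, and the whole route would be no shorter.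

Alternative 2: The cut is C9–C10. The forward step would be an asymmetric intramolecular Heck reaction of the alkenyl triflate A3 (Pd(OAc)2, chiral BINAP): zerovalent palladium inserts into the C10–O bond, adds 6-exo across C9=C11, and β-hydride elimination toward C12 gives a silyl enol ether that is hydrolysed to the aldehyde A4.
- In favour: the triflate fixes C1=C10 as securely as the metathesis does, so the two plans are equal on that point. Quaternary C9 is made under ligand control, and C9 has no β-hydrogen to divert the elimination.
- Against: A3 must already hold C4, C5 and the remote C8, each set separately. The insertion is at a trisubstituted alkene next to C8, so ligand and substrate may be mismatched.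
- Comparison: ring B is built late here and early in the chosen plan. After the key step the C13–C16 unit with its E alkene must still be joined at C12 and the hindered ester cleaved, about six steps, so step economy is worse.

Alternative 3: The cut is C2–C3 and C4–C5. The forward step would be an exo-selective Diels–Alder reaction of the ring B diene A5 with methacrolein A6 under a chiral oxazaborolidinium Lewis acid, giving the aldehyde A7; one chlorite oxidation would finish the synthesis.
- In favour: this is the shortest plan. A5 would come from the triflate stage by one vinyl coupling, the propanoate can be carried, and the mechanism places the alkene at C1=C10, equal to the metathesis. C4 and C5 would be set together under catalyst control. In step count and in setting C4 with C5 it is the better plan.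
- Against: the α-carbon of A6 must bond to the substituted ring terminus C5. The 1-alkyl effect favours this, but the 2-alkyl effect of C9 and the congestion of forming a quaternary centre beside quaternary C9 oppose it. The catalyst must override the ring's own facial bias.
- Comparison: regiochemistry, exo/endo control and facial control all rest on one untested cycloaddition, whereas the chosen plan spreads these tasks over separate, individually precedented steps.

Key step: step 11

Assumptions
- The descriptors of 18 and 19 were recomputed and are 4S,5S,8R,9S for both, identical with the target; the butenyl arm has the length for a six-membered ring, so no structure needed correction.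
- The (R,R) antipode of the diazaborolidine controller in step 9 is taken as the one matched to bond formation on the ring face carrying the C8 and C9 methyls; if the opposite holds, the (S,S) antipode is used and nothing else changes.
- The phosphoramidite enantiomer in step 1 is the one that gives the 3R centre.
- Hex-5-enoic acid, triethyl phosphonoacetate, (tributylstannyl)methanol, propanoic anhydride and the bis-sulfonamide of (R,R)-1,2-diphenylethane-1,2-diamine are taken as purchasable; making the bromoborane from the bis-sulfonamide is not counted as a step.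

## Steps

Step 1
Reactants: 1 2-methylcyclohex-2-en-1-one
Product: 3 trimethyl{[(3R)-2,3-dimethylcyclohex-1-en-1-yl]oxy}silane, via dimethylaluminium enolate 2 (not isolated)
Conditions: Me3Al, Cu(OTf)2 (2 mol %), binaphthol-derived bis(1-phenylethyl)amine phosphoramidite (4 mol %), Et2O, −30 °C; then Me3SiOTf, THF, −30 → 0 °C
Reagents that add atoms: trimethylaluminium C[Al](C)C; trimethylsilyl triflate C[Si](C)(C)OS(=O)(=O)C(F)(F)F
Why: Copper-catalysed asymmetric conjugate addition puts the methyl on C8 with the face chosen by the ligand (3R). O-silylation of the aluminium enolate fixes the enol ether regiospecifically at C9=C10.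

Step 2
Reactants: 3 trimethyl{[(3R)-2,3-dimethylcyclohex-1-en-1-yl]oxy}silane; 4 methyl vinyl ketone
Product: 5 (2S,3R)-2,3-dimethyl-2-(3-oxobutyl)cyclohexan-1-one
Conditions: BF3·OEt2, i-PrOH, CH2Cl2, −78 °C
Reagents that add atoms: none
Why: Mukaiyama–Michael addition forms C9–C11. The C8 methyl sits pseudoaxial beside the C9 methyl, so the enone is attacked anti to it; the chain ends trans to C17 and the two methyls cis (2S).

Step 3
Reactants: 5 (2S,3R)-2,3-dimethyl-2-(3-oxobutyl)cyclohexan-1-one; 6 triethyl phosphonoacetate
Product: 7 ethyl (2E)-5-[(1S,2R)-1,2-dimethyl-6-oxocyclohexyl]-3-methylpent-2-enoate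
Conditions: NaH, THF, 0 → 25 °C
Reagents that add atoms: none
Why: Horner–Wadsworth–Emmons olefination reacts at the open methyl ketone and not at the ring ketone beside quaternary C9; the weakly basic phosphonate anion should not start an aldol closure. The ester should end trans to the larger CH2 branch (E); any Z isomer is removed by chromatography.

Step 4
Reactants: 7 ethyl (2E)-5-[(1S,2R)-1,2-dimethyl-6-oxocyclohexyl]-3-methylpent-2-enoate
Product: 8 ethyl (2E)-5-[(1S,6R)-1,6-dimethyl-2-{[(trifluoromethyl)sulfonyl]oxy}cyclohex-2-en-1-yl]-3-methylpent-2-enoate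
Conditions: Tf2O, 2,6-di-tert-butyl-4-methylpyridine, CH2Cl2, 0 → 25 °C
Reagents that add atoms: triflic anhydride O=S(=O)(OS(=O)(=O)C(F)(F)F)C(F)(F)F
Why: O-sulfonylation of the ketone and loss of a C5 proton give the enol triflate; C9 is quaternary, so only the C5=C10 isomer can form. The conditions are non-basic and leave the acidic γ-hydrogens of the enoate alone.

Step 5
Reactants: 8 ethyl (2E)-5-[(1S,6R)-1,6-dimethyl-2-{[(trifluoromethyl)sulfonyl]oxy}cyclohex-2-en-1-yl]-3-methylpent-2-enoate
Product: 9 (5R,6S)-6-[(3E)-5-hydroxy-3-methylpent-3-en-1-yl]-5,6-dimethylcyclohex-1-en-1-yl trifluoromethanesulfonate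
Conditions: i-Bu2AlH, CH2Cl2, −78 °C; aqueous KNaC4H4O6
Reagents that add atoms: none
Why: 1,2-Reduction of the enoate gives the allylic alcohol without touching the alkene geometry; alkenyl triflates are inert to the aluminium hydride at this temperature.

Step 6
Reactants: 9 (5R,6S)-6-[(3E)-5-hydroxy-3-methylpent-3-en-1-yl]-5,6-dimethylcyclohex-1-en-1-yl trifluoromethanesulfonate
Product: 10 (5R,6S)-6-{(3E)-5-[(tert-butyldimethylsilyl)oxy]-3-methylpent-3-en-1-yl}-5,6-dimethylcyclohex-1-en-1-yl trifluoromethanesulfonate
Conditions: t-BuMe2SiCl, imidazole, DMF, 25 °C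
Reagents that add atoms: tert-butyldimethylsilyl chloride CC(C)(C)[Si](C)(C)Cl
Why: Standard silylation of a primary alcohol; the ether then separates O15 from the second allylic oxygen introduced in step 7.

Step 7
Reactants: 10 (5R,6S)-6-{(3E)-5-[(tert-butyldimethylsilyl)oxy]-3-methylpent-3-en-1-yl}-5,6-dimethylcyclohex-1-en-1-yl trifluoromethanesulfonate
Product: 11 [(5R,6S)-6-{(3E)-5-[(tert-butyldimethylsilyl)oxy]-3-methylpent-3-en-1-yl}-5,6-dimethylcyclohex-1-en-1-yl]methanol
Conditions: Bu3SnCH2OH, Pd(PPh3)4 (5 mol %), LiCl, 1,4-dioxane, 100 °C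
Reagents that add atoms: (tributylstannyl)methanol CCCC[Sn](CCCC)(CCCC)CO
Why: Stille coupling: zerovalent palladium inserts into the C10–O bond, and the α-oxygenated methyl group transfers from tin in preference to butyl. The product is the allylic alcohol with the alkene fixed at C5=C10.

Step 8
Reactants: 11 [(5R,6S)-6-{(3E)-5-[(tert-butyldimethylsilyl)oxy]-3-methylpent-3-en-1-yl}-5,6-dimethylcyclohex-1-en-1-yl]methanol; 12 hex-5-enoic acid
Product: 13 [(5R,6S)-6-{(3E)-5-[(tert-butyldimethylsilyl)oxy]-3-methylpent-3-en-1-yl}-5,6-dimethylcyclohex-1-en-1-yl]methyl hex-5-enoate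
Conditions: EDC·HCl, DMAP (cat.), CH2Cl2, 0 → 25 °C
Reagents that add atoms: none
Why: Steglich esterification of a primary allylic alcohol under neutral conditions; no stereocentre is involved.

Step 9
Reactants: 13 [(5R,6S)-6-{(3E)-5-[(tert-butyldimethylsilyl)oxy]-3-methylpent-3-en-1-yl}-5,6-dimethylcyclohex-1-en-1-yl]methyl hex-5-enoate
Product: 16 2-[(1R,3S,4R)-3-{(3E)-5-[(tert-butyldimethylsilyl)oxy]-3-methylpent-3-en-1-yl}-3,4-dimethyl-2-methylidenecyclohexyl]hex-5-enoic acid (C2 epimers), via boron ketene acetal 14 (not isolated), via boron carboxylate 15 (not isolated)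
Conditions: (4R,5R)-2-bromo-1,3-bis{[3,5-bis(trifluoromethyl)phenyl]sulfonyl}-4,5-diphenyl-1,3,2-diazaborolidine (freshly made from the bis-sulfonamide and BBr3), i-Pr2NEt, CH2Cl2, −78 °C, then −20 → 4 °C; aqueous work-up at pH 4
Reagents that add atoms: (4R,5R)-bromoborane controller BrB1N(S(=O)(=O)c2cc(C(F)(F)F)cc(C(F)(F)F)c2)[C@H](c2ccccc2)[C@@H](c2ccccc2)N1S(=O)(=O)c1cc(C(F)(F)F)cc(C(F)(F)F)c1 (its boron heterocycle is carried by 14 and 15 only)
Why: Enantioselective boron-enolate form of the Ireland–Claisen rearrangement: a chair [3,3] shift makes C4–C5, turns C5=C10 into the C10 methylidene and frees the C18 acid. The ring discriminates poorly between its faces at C5 (CH3 against CH2 on C9, with the methyl face the more crowded), so the C2-symmetric controller, which leaves one enolate face open, fixes C5 (the target's 5S centre; it reads 1R here only because C4 is still tertiary). C4 is left undefined because step 10 makes it planar again.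

Step 10
Reactants: 16 2-[(1R,3S,4R)-3-{(3E)-5-[(tert-butyldimethylsilyl)oxy]-3-methylpent-3-en-1-yl}-3,4-dimethyl-2-methylidenecyclohexyl]hex-5-enoic acid (C2 epimers)
Product: 18 (2S)-2-[(1S,3S,4R)-3-{(3E)-5-[(tert-butyldimethylsilyl)oxy]-3-methylpent-3-en-1-yl}-3,4-dimethyl-2-methylidenecyclohexyl]-2-methylhex-5-enoic acid, via dilithium enediolate 17 (not isolated)
Conditions: LiN(i-Pr)2 (2.5 equiv), THF–DMPU, −78 → 0 °C; MeI, −78 → 0 °C; aqueous work-up at pH 4
Reagents that add atoms: iodomethane CI; lithium diisopropylamide [Li+].CC(C)[N-]C(C)C (its lithium is carried by 17 only)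
Why: C-Alkylation of a carboxylic acid dianion; the enediolate has two equal oxygens, so no enolate geometry has to be controlled. Allylic 1,3-strain holds H5 in the enediolate plane, the face toward C10 (methylidene, quaternary C9) is shielded, and iodomethane should enter from the C6 side, which gives 4S.

Step 11
Reactants: 18 (2S)-2-[(1S,3S,4R)-3-{(3E)-5-[(tert-butyldimethylsilyl)oxy]-3-methylpent-3-en-1-yl}-3,4-dimethyl-2-methylidenecyclohexyl]-2-methylhex-5-enoic acid
Product: 19 (1S,5S,6R,8aS)-5-{(3E)-5-[(tert-butyldimethylsilyl)oxy]-3-methylpent-3-en-1-yl}-1,5,6-trimethyl-1,2,3,5,6,7,8,8a-octahydronaphthalene-1-carboxylic acid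
Conditions: second-generation Grubbs catalyst RuCl2(=CHPh)(H2IMes)(PCy3) (10 mol %, in portions), 1,4-benzoquinone (20 mol %), toluene (0.005 M), 80 °C, argon sparge
Reagents that add atoms: none
Why: The benzylidene exchanges with the unhindered monosubstituted C1 vinyl of 18 to give a ruthenium alkylidene at C1. This adds intramolecularly across the 1,1-disubstituted C10 methylidene with ruthenium on the CH2 terminus; the metallacyclobutane cycloreverts to the C1=C10 alkene and Ru=CH2, which returns to a fresh vinyl group with release of ethylene. The closest known reaction type is ring-closing metathesis of a mono- with a 1,1-disubstituted alkene to a trisubstituted cyclohexene, the usual task of N-heterocyclic-carbene ruthenium catalysts. Ring A closes as a six-membered carbocycle by an intramolecular [2+2]/retro-[2+2] sequence with the new alkene endocyclic, and quaternary C4 in the tether pushes the reacting ends together. No stereocentre is formed and C4, C5, C8 and C9 are untouched, so the configuration of 18 is carried over. The selectivity needed is among three alkenes: initiation is confined to the only monosubstituted one, the trisubstituted C13=C14 alkene would have to close a ring of at least ten members, and high dilution with ethylene removal suppresses dimerisation at C1. The alkene forms exactly between the two carbons that carried the exchanging CH2 groups, so it cannot appear at C5=C10; benzoquinone is added to intercept ruthenium hydrides that could move it.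

Step 12
Reactants: 19 (1S,5S,6R,8aS)-5-{(3E)-5-[(tert-butyldimethylsilyl)oxy]-3-methylpent-3-en-1-yl}-1,5,6-trimethyl-1,2,3,5,6,7,8,8a-octahydronaphthalene-1-carboxylic acid
Product: 20 (1S,5S,6R,8aS)-5-[(3E)-5-hydroxy-3-methylpent-3-en-1-yl]-1,5,6-trimethyl-1,2,3,5,6,7,8,8a-octahydronaphthalene-1-carboxylic acid
Conditions: Bu4NF (3 equiv), THF, 0 → 25 °C; aqueous NH4Cl
Reagents that add atoms: none
Why: Fluoride cleaves the Si–O bond under non-acidic conditions, so neither lactonisation onto C10 nor alkene migration can start; the carboxylate formed in situ is inert.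

Step 13
Reactants: 20 (1S,5S,6R,8aS)-5-[(3E)-5-hydroxy-3-methylpent-3-en-1-yl]-1,5,6-trimethyl-1,2,3,5,6,7,8,8a-octahydronaphthalene-1-carboxylic acid; 21 propanoic anhydride
Product: 22 (1S,5S,6R,8aS)-1,5,6-trimethyl-5-[(3E)-3-methyl-5-(propanoyloxy)pent-3-en-1-yl]-1,2,3,5,6,7,8,8a-octahydronaphthalene-1-carboxylic acid
Conditions: (EtCO)2O, pyridine, DMAP (5 mol %), CH2Cl2, 0 °C; then aqueous NaHCO3, 25 °C
Reagents that add atoms: none
Why: Nucleophilic catalysis transfers the acyl group to the unhindered primary allylic alcohol. The neopentyl-type C18 carboxylate can at most form a mixed anhydride, which the bicarbonate work-up hydrolyses at the propanoyl carbonyl, returning the free acid.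

## Compound list

1 | 2-methylcyclohex-2-en-1-one | CC1=CCCCC1=O | starting material
2 | dimethylaluminium (3R)-2,3-dimethylcyclohex-1-en-1-olate | C[C@@H]1CCCC(O[Al](C)C)=C1C | intermediate
3 | trimethyl{[(3R)-2,3-dimethylcyclohex-1-en-1-yl]oxy}silane | C[C@@H]1CCCC(O[Si](C)(C)C)=C1C | intermediate
4 | methyl vinyl ketone | CC(=O)C=C | starting material
5 | (2S,3R)-2,3-dimethyl-2-(3-oxobutyl)cyclohexan-1-one | CC(=O)CC[C@]1(C)C(=O)CCC[C@H]1C | intermediate
6 | triethyl phosphonoacetate | CCOC(=O)CP(=O)(OCC)OCC | starting material
7 | ethyl (2E)-5-[(1S,2R)-1,2-dimethyl-6-oxocyclohexyl]-3-methylpent-2-enoate | CCOC(=O)/C=C(\C)CC[C@]1(C)C(=O)CCC[C@H]1C | intermediate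
8 | ethyl (2E)-5-[(1S,6R)-1,6-dimethyl-2-{[(trifluoromethyl)sulfonyl]oxy}cyclohex-2-en-1-yl]-3-methylpent-2-enoate | CCOC(=O)/C=C(\C)CC[C@]1(C)C(OS(=O)(=O)C(F)(F)F)=CCC[C@H]1C | intermediate
9 | (5R,6S)-6-[(3E)-5-hydroxy-3-methylpent-3-en-1-yl]-5,6-dimethylcyclohex-1-en-1-yl trifluoromethanesulfonate | OC/C=C(\C)CC[C@]1(C)C(OS(=O)(=O)C(F)(F)F)=CCC[C@H]1C | intermediate
10 | (5R,6S)-6-{(3E)-5-[(tert-butyldimethylsilyl)oxy]-3-methylpent-3-en-1-yl}-5,6-dimethylcyclohex-1-en-1-yl trifluoromethanesulfonate | CC(C)(C)[Si](C)(C)OC/C=C(\C)CC[C@]1(C)C(OS(=O)(=O)C(F)(F)F)=CCC[C@H]1C | intermediate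
11 | [(5R,6S)-6-{(3E)-5-[(tert-butyldimethylsilyl)oxy]-3-methylpent-3-en-1-yl}-5,6-dimethylcyclohex-1-en-1-yl]methanol | CC(C)(C)[Si](C)(C)OC/C=C(\C)CC[C@]1(C)C(CO)=CCC[C@H]1C | intermediate
12 | hex-5-enoic acid | C=CCCCC(=O)O | starting material
13 | [(5R,6S)-6-{(3E)-5-[(tert-butyldimethylsilyl)oxy]-3-methylpent-3-en-1-yl}-5,6-dimethylcyclohex-1-en-1-yl]methyl hex-5-enoate | CC(C)(C)[Si](C)(C)OC/C=C(\C)CC[C@]1(C)C(COC(=O)CCCC=C)=CCC[C@H]1C | intermediate
14 | boron ketene acetal of 13 with the (4R,5R)-diazaborolidine on the enolate oxygen (enolate geometry not specified) | CC(C)(C)[Si](C)(C)OC/C=C(\C)CC[C@]1(C)C(COC(=CCCC=C)OB2N(S(=O)(=O)c3cc(C(F)(F)F)cc(C(F)(F)F)c3)[C@H](c3ccccc3)[C@@H](c3ccccc3)N2S(=O)(=O)c2cc(C(F)(F)F)cc(C(F)(F)F)c2)=CCC[C@H]1C | intermediate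
15 | (4R,5R)-diazaborolidinyl ester of acid 16 (boron carboxylate, C4 of the halimane skeleton unspecified) | CC(C)(C)[Si](C)(C)OC/C=C(\C)CC[C@]1(C)C(=C)[C@@H](C(CCC=C)C(=O)OB2N(S(=O)(=O)c3cc(C(F)(F)F)cc(C(F)(F)F)c3)[C@H](c3ccccc3)[C@@H](c3ccccc3)N2S(=O)(=O)c2cc(C(F)(F)F)cc(C(F)(F)F)c2)CC[C@H]1C | intermediate
16 | 2-[(1R,3S,4R)-3-{(3E)-5-[(tert-butyldimethylsilyl)oxy]-3-methylpent-3-en-1-yl}-3,4-dimethyl-2-methylidenecyclohexyl]hex-5-enoic acid (C2 epimers) | CC(C)(C)[Si](C)(C)OC/C=C(\C)CC[C@]1(C)C(=C)[C@@H](C(CCC=C)C(=O)O)CC[C@H]1C | intermediate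
17 | dilithium enediolate of 16 | CC(C)(C)[Si](C)(C)OC/C=C(\C)CC[C@]1(C)C(=C)[C@@H](C(CCC=C)=C(O[Li])O[Li])CC[C@H]1C | intermediate
18 | (2S)-2-[(1S,3S,4R)-3-{(3E)-5-[(tert-butyldimethylsilyl)oxy]-3-methylpent-3-en-1-yl}-3,4-dimethyl-2-methylidenecyclohexyl]-2-methylhex-5-enoic acid | CC(C)(C)[Si](C)(C)OC/C=C(\C)CC[C@]1(C)C(=C)[C@@H]([C@](C)(CCC=C)C(=O)O)CC[C@H]1C | intermediate
19 | (1S,5S,6R,8aS)-5-{(3E)-5-[(tert-butyldimethylsilyl)oxy]-3-methylpent-3-en-1-yl}-1,5,6-trimethyl-1,2,3,5,6,7,8,8a-octahydronaphthalene-1-carboxylic acid | CC(C)(C)[Si](C)(C)OC/C=C(\C)CC[C@]1(C)C2=CCC[C@](C)(C(=O)O)[C@H]2CC[C@H]1C | intermediate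
20 | (1S,5S,6R,8aS)-5-[(3E)-5-hydroxy-3-methylpent-3-en-1-yl]-1,5,6-trimethyl-1,2,3,5,6,7,8,8a-octahydronaphthalene-1-carboxylic acid | OC/C=C(\C)CC[C@]1(C)C2=CCC[C@](C)(C(=O)O)[C@H]2CC[C@H]1C | intermediate
21 | propanoic anhydride | CCC(=O)OC(=O)CC | starting material
22 | (1S,5S,6R,8aS)-1,5,6-trimethyl-5-[(3E)-3-methyl-5-(propanoyloxy)pent-3-en-1-yl]-1,2,3,5,6,7,8,8a-octahydronaphthalene-1-carboxylic acid | CCC(=O)OC/C=C(\C)CC[C@]1(C)C2=CCC[C@](C)(C(=O)O)[C@H]2CC[C@H]1C | target

## Step count and least certain steps

Total: 13 steps. Longest linear sequence: 13 steps (1 to 22).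

Step 11 (key step). The metallacyclobutane at the C10 methylidene, which lies between quaternary C9 and the C5 that bears quaternary C4, may form too slowly. Intermolecular metathesis at the C1 vinyl, hydride-induced migration of the terminal alkene, or catalyst decay in the presence of the free acid could then take over. The fallback sets out from 18: the acid is masked with Me3SiCHN2 in MeOH–toluene as the methyl ester F1, and the ring is closed with the more reactive molybdenum imido alkylidene Mo(=CHCMe2Ph)(=N-2,6-i-Pr2C6H3)[OCMe(CF3)2]2 in benzene, which tolerates esters but not free acids, to give the bicyclic methyl ester F2. The hindered ester is then cleaved at the methyl carbon with LiSPr in HMPA at 25 °C, and the route is rejoined at 19.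

Step 9. The controller may be mismatched with the ring's own preference for bonding on the face away from the two methyls, which would erode the facial selectivity at C5; the bulky boron ketene acetal may also rearrange only slowly at low temperature. The fallback sets out from 13 and gives up reagent control. The silyl ketene acetal rearrangement (LiN(i-Pr)2, Me3SiCl, THF, −78 → 60 °C) gives 16 together with its C5 epimer, and step 10 is run on the mixture. The C5 epimers are then separated by reversible lactonisation: I2 and NaHCO3 in MeCN convert the wanted acid into the iodolactone F3, which is purified by chromatography or crystallisation, and Zn dust in AcOH–THF returns the unsaturated acid by reductive elimination. The route is rejoined at 18.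

Step 10. Deprotonation of the congested α,β-branched carboxylate may be incomplete, and the facial selectivity of the enediolate alkylation may be low or opposite to the allylic-strain model. The fallback sets out from 11 and inverts the order in which the two C4 substituents arrive, so that the same facial preference gives the other C4 configuration. Alcohol 11 is esterified with propanoic acid (EDC·HCl, DMAP) to the propanoate F4, which is rearranged under the conditions of step 9 to the 2-methyl acid F5. The enediolate of F5 (LiN(i-Pr)2, THF–DMPU) is then alkylated with 4-bromobut-1-ene, and the route is rejoined at 18.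

Step 7. Transfer of the sp3 hydroxymethyl group from tin to the hindered alkenylpalladium may be slow, allowing butyl transfer or reduction of the triflate. The fallback sets out from 10: methoxycarbonylation (CO 1 atm, Pd(OAc)2, PPh3, Et3N, MeOH–DMF, 60 °C) gives the unsaturated methyl ester F6, and i-Bu2AlH in CH2Cl2 at −78 °C reduces it. The route is rejoined at 11.

Step 4. O-Sulfonylation of the ketone beside quaternary C9 may be incomplete, and the cationic intermediate may be diverted by the enoate. The fallback sets out from 7 and removes the enoate before a base-mediated triflation. Excess i-Bu2AlH reduces ester and ketone to the diol F7 (carbinol epimers at the ring), t-BuMe2SiCl with imidazole at −20 °C silylates only the primary allylic hydroxyl to give F8, and Dess–Martin periodinane restores the ring ketone F9. KN(SiMe3)2 and PhNTf2 in THF at −78 °C then give the triflate, and the route is rejoined at 10.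

## Further compounds

F1 | step 11 | methyl (2S)-2-[(1S,3S,4R)-3-{(3E)-5-[(tert-butyldimethylsilyl)oxy]-3-methylpent-3-en-1-yl}-3,4-dimethyl-2-methylidenecyclohexyl]-2-methylhex-5-enoate | CC(C)(C)[Si](C)(C)OC/C=C(\C)CC[C@]1(C)C(=C)[C@@H]([C@](C)(CCC=C)C(=O)OC)CC[C@H]1C
F2 | step 11 | methyl (1S,5S,6R,8aS)-5-{(3E)-5-[(tert-butyldimethylsilyl)oxy]-3-methylpent-3-en-1-yl}-1,5,6-trimethyl-1,2,3,5,6,7,8,8a-octahydronaphthalene-1-carboxylate | CC(C)(C)[Si](C)(C)OC/C=C(\C)CC[C@]1(C)C2=CCC[C@](C)(C(=O)OC)[C@H]2CC[C@H]1C
F3 | step 9 | iodolactone of 18 (γ-lactone from C18 oxygen to C10, iodomethyl on C10, cis-fused to ring B) | CC(C)(C)[Si](C)(C)OC/C=C(\C)CC[C@]1(C)C2(CI)OC(=O)[C@@](C)(CCC=C)[C@H]2CC[C@H]1C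
F4 | step 10 | [(5R,6S)-6-{(3E)-5-[(tert-butyldimethylsilyl)oxy]-3-methylpent-3-en-1-yl}-5,6-dimethylcyclohex-1-en-1-yl]methyl propanoate | CC(C)(C)[Si](C)(C)OC/C=C(\C)CC[C@]1(C)C(COC(=O)CC)=CCC[C@H]1C
F5 | step 10 | 2-[(1R,3S,4R)-3-{(3E)-5-[(tert-butyldimethylsilyl)oxy]-3-methylpent-3-en-1-yl}-3,4-dimethyl-2-methylidenecyclohexyl]propanoic acid (C2 epimers) | CC(C)(C)[Si](C)(C)OC/C=C(\C)CC[C@]1(C)C(=C)[C@@H](C(C)C(=O)O)CC[C@H]1C
F6 | step 7 | methyl (5R,6S)-6-{(3E)-5-[(tert-butyldimethylsilyl)oxy]-3-methylpent-3-en-1-yl}-5,6-dimethylcyclohex-1-ene-1-carboxylate | CC(C)(C)[Si](C)(C)OC/C=C(\C)CC[C@]1(C)C(C(=O)OC)=CCC[C@H]1C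
F7 | step 4 | (2E)-5-[(1S,2R)-6-hydroxy-1,2-dimethylcyclohexyl]-3-methylpent-2-en-1-ol (carbinol epimers) | OC/C=C(\C)CC[C@]1(C)C(O)CCC[C@H]1C
F8 | step 4 | (2S,3R)-2-{(3E)-5-[(tert-butyldimethylsilyl)oxy]-3-methylpent-3-en-1-yl}-2,3-dimethylcyclohexan-1-ol (carbinol epimers) | CC(C)(C)[Si](C)(C)OC/C=C(\C)CC[C@]1(C)C(O)CCC[C@H]1C
F9 | step 4 | (2S,3R)-2-{(3E)-5-[(tert-butyldimethylsilyl)oxy]-3-methylpent-3-en-1-yl}-2,3-dimethylcyclohexan-1-one | CC(C)(C)[Si](C)(C)OC/C=C(\C)CC[C@]1(C)C(=O)CCC[C@H]1C
A1 | alternative 1 | methyl (2S,3E,5E)-2-{(4E,8E)-10-[(tert-butyldimethylsilyl)oxy]-5,8-dimethyl-3-oxodeca-4,8-dien-1-yl}-2-methylhepta-3,5-dienoate | CC(C)(C)[Si](C)(C)OC/C=C(\C)CC/C(C)=C/C(=O)CC[C@](C)(C(=O)OC)/C=C/C=C/C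
A2 | alternative 1 | cis-fused 1-oxo-6-ene decalin methyl ester with C4, C5, C8, C9 set and the silylated side chain | CC(C)(C)[Si](C)(C)OC/C=C(\C)CC[C@]1(C)[C@H]2C(=O)CC[C@](C)(C(=O)OC)[C@H]2C=C[C@H]1C
A3 | alternative 2 | methyl (1S,2R)-2-{(3R,4E)-6-[(tert-butyldimethylsilyl)oxy]-3,4-dimethylhex-4-en-1-yl}-1-methyl-3-{[(trifluoromethyl)sulfonyl]oxy}cyclohex-3-ene-1-carboxylate | COC(=O)[C@@]1(C)CCC=C(OS(=O)(=O)C(F)(F)F)[C@@H]1CC[C@@H](C)/C(C)=C/CO[Si](C)(C)C(C)(C)C
A4 | alternative 2 | methyl 12-oxo-13,14,15,16-tetranor-ent-halim-1(10)-en-18-oate | O=CC[C@]1(C)C2=CCC[C@](C)(C(=O)OC)[C@H]2CC[C@H]1C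
A5 | alternative 3 | (2E)-5-[(1S,6R)-2-ethenyl-1,6-dimethylcyclohex-2-en-1-yl]-3-methylpent-2-en-1-yl propanoate | CCC(=O)OC/C=C(\C)CC[C@]1(C)C(C=C)=CCC[C@H]1C
A6 | alternative 3 | methacrolein | CC(=C)C=O
A7 | alternative 3 | ent-halima-1(10),13E-dien-18-al 15-propanoate | CCC(=O)OC/C=C(\C)CC[C@]1(C)C2=CCC[C@](C)(C=O)[C@H]2CC[C@H]1C
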